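Friday's flask differs from the delta run by 2.00 µM of initiator, and Saturday's differs from the epsilon run by 8.00 µM, so each has a near twin.

| setting | delta | epsilon | Saturday's | Friday's |
|---|---|---|---|---|
| free monomer | 31 mM | 31 mM | 31 mM | 31 mM |
| transfer agent | 9.3 mM | 9.3 mM | 9.30 mM | 9.30 mM |
| initiator | 18 µM | 54 µM | 62 µM | 20 µM |
| impurity | 13 µM | 13 µM | 13 µM | 13 µM |
| remark | run made earlier | run made earlier |  |  |
| time |  |  | 6.0 min | 6.0 min |

| run | time / min | monomer in chains / % | free monomer / % |
|---|---|---|---|
| delta | 1.00 | 63 | 38 |
| delta | 2.00 | 65 | 34 |
| delta | 3.00 | 68 | 33 |
| delta | 4.00 | 64 | 33 |
| epsilon | 0.500 | 96 | 7 |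
| epsilon | 1.33 | 100 | 3 |
| epsilon | 2.50 | 100 | 0 |
| epsilon | 4.00 | 100 | 2 |

(each reading ± 1.5 percentage points)

- the average divides the monomer in chains by the number of chains begun, living and dead together
- the analysis behind the earlier runs scatters by 1.5 percentage points, standard deviation
- what may be going on: free monomer + initiator -> living end + monomer in chains; free monomer + living end -> monomer in chains + living end; living end + transfer agent -> dead chain; initiator + impurity -> spent initiator A; 2 initiator -> spent initiator B
- the earlier runs do not show the number of chains; that part of a forecast is a guess

- which of the two ends with the longer chains by the average number of monomer units in a chain (chains begun, living or dead) ("neither" if they lie within 10%) (Saturday's / Friday's / neither)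
- average number of monomer units in a chain (chains begun, living or dead) at the end, Saturday's
- average number of monomer units in a chain (chains begun, living or dead) at the end, Friday's

Each living end adds free monomer until transfer agent stops it. Transfer agent far outnumbers the ends, so that death is pseudo-first-order. Call ln([free monomer] charged / [free monomer] left) the dose. The delta readings level off at a dose of 1.11, and the reading at 1.00 min gives a death rate of 2.06 /min. With that rate, the reading of the epsilon run at 0.500 min gives a final dose of 4.13.

As a first answer, let impurity destroy its equal of initiator. That leaves 5.00 µM and 41.0 µM, a ratio of 8.20, but the doses stand at only 3.73. Go round again and use the difference between the runs, since both hold the same impurity. The dose gained per unit of extra initiator, 0.0840 /µM, then also turns a dose into chains.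

From the delta run, Friday's gets a dose of 1.28, which means 72.1% reacted and a length of 1470. Saturday's gets 4.81, and its length comes to 538.

The forecast names Friday's, with 680 for Saturday's and 3400 for Friday's, both above this reckoning , and warns: "Chain counts are guessed, and Friday's is sensitive to the small difference from the impurity level."

The flasks give 648 for Saturday's and 2010 for Friday's, so Friday's has the longer chains, and the difference in initiator is the main reason for that gap: Friday's stands at 2010, and with that difference taken away at 648.

    free monomer + initiator → living end + monomer in chains (k = 57.0 /M/s)
    free monomer + living end → monomer in chains + living end, rate k2*[living end]*[free monomer] (k = 4900 /M/s)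
    living end + transfer agent → dead chain (kL = 4.70 /M/s)
    initiator + impurity → spent initiator A (k = 1.90 × 10⁵ /M/s)
    2 initiator → spent initiator B (k = 950 /M/s)

Friday's keeps 29% of its free monomer, a dose of 1.22, which at 0.0840 /µM reads as 14.5 µM of chains, while that flask holds 0.0109 mM of dead chain. Now take the neighbour, like Saturday's but with 0.022 mM of impurity. It keeps 1.2% of its free monomer against 0.47%, which lowers the dose by 0.953, and 0.0840 /µM reads that as 11.3 µM fewer chains. The neighbour holds 0.0392 mM of dead chain against 0.0477 mM in Saturday's, and its average length is 781.

The numbers in the tables were computed with constants of no real substance.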